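The data were computed with made-up constants; scatter was added.

At early times the amber run moves fast: at 0.500 d you already read 37.8% of D and 18.5% of Q, and from 2.50 d on both lie flat within the scatter.

| setting | amber | violet | flask |
|---|---|---|---|
| L | 1 M | 2 M | 2.0 M |
| Z | 1 M | 0.50 M | 1.00 M |
| remark | run made earlier | run made earlier |  |
| time |  |  | 15 d |

| run | time / d | D / % | Q / % |
|---|---|---|---|
| amber | 0.500 | 37.8 | 18.5 |
| amber | 1.25 | 43.6 | 21.0 |
| amber | 2.50 | 44.3 | 21.4 |
| amber | 4.00 | 44.0 | 21.3 |
| amber | 5.00 | 43.7 | 21.4 |
| amber | 8.00 | 43.9 | 21.5 |
| amber | 10.0 | 43.8 | 21.3 |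
| violet | 0.625 | 47.8 | 23.7 |
| violet | 1.25 | 55.1 | 26.9 |
| violet | 2.50 | 55.7 | 27.3 |
| violet | 5.00 | 56.0 | 27.0 |
| violet | 10.0 | 55.8 | 27.6 |

(scatter of a reading: 0.3 percentage points)

- the reaction counts as stopped when no species that holds the L changes by six tenths of a point or more over the second half of the time

- at 15 d, what has stopped the reaction, if anything has (forward and back rates have come level / it is still moving / all of L has reacted)
- the D standing at 15 d, as a percentage of the L charged
- the Q standing at 15 d, as a percentage of the L charged

At the last amber reading D takes 67.3% of D plus Q, and at the first reading 67.1%, so you can treat this as a fixed split. But D plus Q stands at 65.1%, so the rest of the L charged is not in these two.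

My reckoning is that L gives D and Q by first-order steps, and L plus Z gives an unseen product, one to one. Call x the D plus Q made, in M. Let κ be the crossover concentration, the Z concentration at which L goes equally fast both ways, a selectivity factor in concentration units. Then Z left is its charge times exp(−x/κ). The last amber reading has x = 0.651 M and, if no L stands, Z left 0.651 M, so κ reads 1.52 M.

You should object that this assumes no L on the plateau, and that flat readings do not by themselves tell that apart from forward and back rates come level. Violet is the test: x = 1.67 M and Z left 0.168 M give κ = 1.53 M, close to amber. So I expect the L of this flask to have reacted by 15 d, which is longer than the 2.50 d after which the runs lie flat.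

Here x and Z depend on each other: x = charged L − charged Z + Z left. Starting from x equal to the L charge gives 1.27 M, and feeding back gives 1.43 M, 1.39 M, 1.40 M. My split then gives D 47.1% and Q 22.9%.

The forecast answers forward and back rates have come level, with D 48.3% and Q 23.6%, on the best guess that “Z ties up L reversibly as a complex”. It differs from mine on the stop and on both amounts.

The flask gives all of L has reacted: L, the limiting reagent, stands at 0% at 15.0 d, with D 47.1%, Q 22.9% and a further product J 30.0%.

    L → Q (k = 0.0370 h⁻¹)
    L + Z → J (k = 0.0740 L mol⁻¹ h⁻¹)
    L → D (k = 0.0760 h⁻¹)

κ puts Z left in this flask at 39.8% of its charge, and the flask holds 40%. With 2.5 M of Z in the neighbour, the feedback swings, so average each x with what it returns: from 1.40 M you get 0.947 M, then 0.893 M, which gives D 30.0%. The neighbour stands at D 30.0%, Q 14.6% and J 55.3%.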